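With time the summer run stops moving: target and cross product stand at 36% and 62% by 8.00 h, and at 39% and 61% by 20.0 h.

| setting | autumn | summer | cedar | ash |
|---|---|---|---|---|
| starting material | 0.067 M | 0.050 M | 0.10 M | 0.10 M |
| partner | 1.5 equiv | 1.5 equiv | 0.380 equiv | 1.50 equiv |
| second substrate | 1 equiv | 1 equiv | 0.250 equiv | 1.00 equiv |
| remark | run made earlier | run made earlier |  |  |
| time |  |  | 8.0 h | 30 h |

| run | time / h | target / % | cross product / % |
|---|---|---|---|
| autumn | 5.00 | 39 | 60 |
| autumn | 10.0 | 39 | 57 |
| autumn | 15.0 | 41 | 57 |
| autumn | 20.0 | 36 | 60 |
| summer | 1.33 | 20 | 43 |
| summer | 3.00 | 33 | 53 |
| summer | 8.00 | 36 | 62 |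
| summer | 20.0 | 39 | 61 |

(readings scatter by 2 percentage points)

1. the winner by share of target in all that became target or cross product; "neither" if no more than 2 percentage points parts them (cedar / ash / neither)
2. share of target in all that became target or cross product, cedar
3. share of target in all that became target or cross product, ash

- what was read earlier has a scatter of 2 percentage points, one standard deviation

1. I take each product to form from starting material and one partner molecule or one second substrate molecule. The rate of target over the rate of cross product then holds no [starting material]: it is [partner]/[second substrate] divided by a selectivity factor. Summer's last reading gives 3.13 for this factor, the decades of second substrate lost per decade of partner lost.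

2. That rate ratio starts at 0.486 in cedar and 0.480 in ash, so the two start level. Ash has summer's equivalents, so I take summer's share, 39.0%.

3. In summer, second substrate falls at 0.184 h⁻¹, counted in decades, over the first 1.33 h, while [starting material] averages 0.685 of its charge. Cedar charges twice that concentration, so its rate starts at 0.536 h⁻¹.

4. In cedar I let this rate slow in step with [starting material]. Target forms alongside cross product, so as a rough guess at the mean over the run I subtract from the charge the second substrate's charge and half the partner's. That leaves 0.560 of charge, so 8.0 h gives 2.40 decades.

5. Dividing by the factor, partner falls to 17.1% of its charge. Target is then 31.5% and cross product 0.250 of the starting charge, a share of 55.8%.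

The forecast names cedar: cedar 56% (49% to 62%), ash 39.5% (36% to 43%), holding that “the share is concentration independent”.

    starting material + partner → target (k = 0.00100 L mol⁻¹ s⁻¹)
    second substrate + partner → second product (k = 2.80 × 10⁻⁵ L mol⁻¹ s⁻¹)
    starting material + second substrate → cross product (k = 0.00380 L mol⁻¹ s⁻¹)
    2 second substrate → homo dimer (k = 3.50 × 10⁻⁴ L mol⁻¹ s⁻¹)

Cedar gives 55.9% and ash 39.0%, so the winner is cedar, as forecast. At 8.00 h cedar holds 0.17% of its second substrate and 19% of its partner. That second substrate is 2.76 decades down, and the factor turns this into partner at 13.1%, lower than the flask holds.

Now take cedar with 1.50 equiv of partner. One decade of second substrate costs 47.9% left of partner, so target 78.1% and cross product 22.5%, together about the charge, a share of 77.6%. The flask gives 76.9%.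

The runs stem from a simulated flask on assumed constants, noise included.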